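The top target readings fall as the charge rises: 29.7% in the summer run and 25.5% in the noon run, both at 8.00 min.

| flask | substrate | remark | time |
|---|---|---|---|
| summer | 0.20 M | run made earlier |  |
| noon | 0.30 M | run made earlier |  |
| flask | 0.40 M |  | 15 min |

| run | time / min | target / % | substrate / % |
|---|---|---|---|
| summer | 1.50 | 13.0 | 38.8 |
| summer | 2.50 | 20.0 | 25.1 |
| summer | 4.00 | 26.0 | 13.7 |
| summer | 8.00 | 29.7 | 2.9 |
| summer | 12.0 | 26.7 | 1.3 |
| noon | 1.50 | 11.6 | 33.6 |
| noon | 2.50 | 18.4 | 20.6 |
| noon | 4.00 | 23.0 | 10.6 |
| noon | 8.00 | 25.5 | 2.6 |
| noon | 12.0 | 22.8 | 0.5 |

(readings scatter by 0.5 percentage points)



* when, up to 15 min, the flask holds most target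
* the amount of target, in percent of the substrate charged, at that time
* the first time at which target reaches 6.8%, in the same percent, in min

Question: what takes the amount away?
Answer: I take substrate to leave by two routes. One is first-order, with constant k. The other is second-order, and I count it as lost to target. For the fraction f of the charge still present, the loss rate is then k·f plus k·x·f·f. Here x is a crowding number, proportional to the charge.

Question: how do you read x?
Answer: At a fixed time, the inverse of f is a straight line in the charge, and its value at no charge is exp(kt). The two runs at 2.50 min put that value at 2.24. So k is 0.323 /min, and summer has x of 1.40. That is one pair of readings, so both carry its scatter.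

Question: what follows at the two ends?
Answer: At small x the first-order route takes the charge. At large x its part sinks like ln(x)/x. The form ln(1+x)/x joins these ends. It gives 0.625 for summer and 0.539 for noon. I call this the kept share, the part of the charge leaving by the first-order route, which is an integral selectivity.

Question: why should the top reading follow it?
Answer: That is an assumption, so test it. Top reading per kept share is 0.475 in summer and 0.473 at noon. The top readings played no part in finding x.

Question: and the flask?
Answer: Its x scales to 2.80 and its kept share is 0.477. My reckoning therefore gives a peak of 22.6%. It gives no times.

The forecast gives 23% at 7 min and the asked level at 0.95 min, on the ground that “Peak target tracks this share”, with a share of about 0.52 for this flask where my kept share is 0.477.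

The flask gives 22.7% at 6.62 min and reaches the asked level at 0.974 min.

    intermediate ⇌ isomer of the product (K = 16.0, k = 0.00210 /s)
    intermediate ⇌ target (K = 2.00, k = 0.0170 /s)
    2 substrate → self-condensation product (k = 0.0200 /M/s)
    substrate → intermediate (k = 0.00540 /s)

The neighbour flask is the same flask with 0.10 M of substrate. Its x scales to 0.700, so its kept share is 0.758. The same top reading per kept share then gives a peak of 35.9%, and the simulation gives 35.8%. The reckoned waste in this neighbour is 24.2% of its charge. At 15.0 min, with 0.45% of its substrate left, its self-condensation product, counted as the substrate it holds, stands at 25.2%.

The data were computed for an exercise, noise included.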